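The e-folding was my unit: for each closed flask I counted the e-foldings of starting material gone when it stopped falling, the natural logarithm of charge over remainder, and called that number the stall depth.

the same everywhere: starting material 20 mM
- autumn: reagent 22 mM; initiator 0.20 mM; run made earlier
- dusk: reagent 22 mM; initiator 0.30 mM; run made earlier
- flask: reagent 22.0 mM; initiator 0.40 mM; time 5.0 h

| run | time / h | first chain carrier / % | over-reaction product / % | target / % | starting material / % |
|---|---|---|---|---|---|
| autumn | 0.200 | 0.4 | 0.5 | 13.2 | 86.7 |
| autumn | 0.667 | 0.1 | 1.9 | 30.0 | 67.5 |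
| autumn | 1.00 | 0 | 2.5 | 34.6 | 61.2 |
| autumn | 1.50 | 0 | 6.1 | 36.7 | 55.1 |
| autumn | 2.50 | 0.1 | 9.3 | 37.2 | 52.3 |
| autumn | 3.00 | 0 | 11.8 | 34.2 | 51.4 |
| dusk | 0.500 | 0.7 | 2.1 | 30.3 | 64.9 |
| dusk | 1.00 | 0.1 | 3.4 | 42.0 | 52.4 |
| dusk | 1.50 | 0 | 5.9 | 44.8 | 46.3 |
| dusk | 2.00 | 0 | 9.4 | 45.5 | 42.7 |
| dusk | 2.50 | 0 | 10.9 | 44.6 | 42.5 |
| dusk | 3.00 | 0 | 12.6 | 42.9 | 42.4 |

(standard deviation of a reading: 0.5 percentage points)

1. the species that holds most of what was charged as starting material, at 5.0 h (over-reaction product / target / starting material / first chain carrier)
2. the largest share itself, whichever of these holds it, in percent of the starting material charged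

- the numbers in the tables scatter by 0.5 percentage points (one standard deviation)

In the dusk run starting material read 42.7 %, 42.5 % and 42.4 % over its last readings, and in the autumn run 52.3 % and 51.4 %, so I took the final readings as stalls. That gave a depth of 0.666 for the autumn run and 0.858 for the dusk run.

I had two ways to the flask. A root law in charged [initiator], scaled from the dusk run, leaves 37.1 %. The second way reads the growth of depth with [initiator] from the two runs themselves. This is the stall exponent 0.627, an apparent order in initiator, and it leaves 35.8 %.

To see which way cheats, I sent the root law from the autumn run to the dusk run. It gave 44.3 % against the 42.4 % read, a gap of 1.9 percentage points beside a scatter of 0.5 points, so I kept the exponent, though it meets both runs by construction.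

Over-reaction product gained 6.7 points in the dusk run from 1.50 h to 3.00 h. Run on at that pace to 5.0 h, it gave my estimate for the flask, 21.5 %. The dusk balance lacked 2.10 %, so I reckoned target in the flask at 40.6 %, above starting material.

The forecast also named target, at 39 %, a lower share than mine, on the ground that “The stalled conversion fits a square-root dependence on initiator”.

    initiator → 2 initiating radical (k = 0.0330 min⁻¹)
    starting material + initiating radical → capped initiator + first chain carrier (k = 1.50 × 10⁵ M⁻¹ s⁻¹)
    reagent + first chain carrier → target + second chain carrier (k = 2.20 × 10⁵ M⁻¹ min⁻¹)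
    starting material + second chain carrier → by-product + first chain carrier (k = 1.20 × 10⁵ M⁻¹ min⁻¹)
    first chain carrier → ended carrier (k = 57.0 min⁻¹)
    2 first chain carrier → ended chains A (k = 2.10 × 10⁷ M⁻¹ s⁻¹)
    2 second chain carrier → ended chains B (k = 1.50 × 10⁶ M⁻¹ s⁻¹)
    reagent + target → over-reaction product (k = 0.160 M⁻¹ min⁻¹)

The flask gave target at 44.2 %, with starting material at 34.3 %. Initiator was down to 0.708 % of its charge at 2.50 h, when starting material already stood at 35.1 %. The stall depth of the flask came to 1.07. In a neighbouring flask, the same but with 0.68 mM of initiator, the exponent 0.627 gives a depth of 1.43, which leaves 23.9 %. That neighbour flask held 20 % of its starting material at 5.00 h.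

(The earlier runs and the new flask stem from a simulated flask for an exercise; scatter was added.)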